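Readings and results are simulated from invented constants; scatter was added.

Read the south-west run from its end and ask how much product is still missing.

| setting | south-west | north | south-east |
|---|---|---|---|
| substrate | 100 mM | 100 mM | 100 mM |
| coupling partner | 80.0 mM | 240 mM | 80.0 mM |
| free catalyst | 3.00 mM | 3.00 mM | 3.00 mM |
| time |  |  | 480 h |

- south-west run (time / h: [product] / mM): 27: 66.5; 53: 71.3; 80: 73.7; 110: 75.3; 130: 76.7; 160: 77.6
- north run (time / h: [product] / mM): 27: 99.2; 53: 100.1; 80: 99.6; 110: 99.7; 130: 99.1; 160: 98.2

(readings scatter by 0.8 mM)

- how the opening rate goes with [coupling partner] round the charge of the south-west run: the exponent of the rate at two percent of substrate gone to product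
- product in the south-east run at 480 h, as a share of the substrate charged

- Overall: substrate + coupling partner -> product, with free catalyst as catalyst.
- Constant volume, constant temperature.
- Bound and free are read together.
- "The second partner" is coupling partner.
- An order is taken over about fifteen percent of the charge, up and down.

Each product takes one substrate and one coupling partner. In the south-west run the coupling partner is the limiting reagent, 80.0 mM against 100 mM of substrate, so product has a ceiling of 80.0 mM. I call the distance below that ceiling the gap, which is also the coupling partner left.

The south-west gap is 6.30 mM at 80 h and 2.40 mM at 160 h. I suppose that equal stretches of time remove equal fractions of it. Those readings then give 82.9 h as the gap life τ, the time in which the gap shrinks by the factor e. This is a reading, since a scatter of 0.8 mM sits on the last gap.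

Two times now matter: τ and the wait from the last reading to the asked time, 320 h. The south-east flask has the south-west charge, so I let it follow the same curve. Its wait is longer than τ, at 3.86 lives, and the gap falls to 0.0505 mM. I therefore expect the ceiling, 80.0 %, less that gap. The readings begin at 27 h, with 66.5 mM already made, so they show no opening rate, and my exponent of one for the coupling partner is a guess.

The forecast gives 79.7 % and an exponent of 1.5, holding that the rate “seems to rise more steeply than first order”.

The south-east flask gives 80.0 %, and the exponent is 1.0, under these steps:

    free catalyst + substrate ⇌ catalyst-substrate complex, settled at all times (43.50 /M)
    catalyst-substrate complex + coupling partner → product + free catalyst + by-product (78.12 /M/h)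
    free catalyst → spent catalyst (0.4320 /h)
    substrate + coupling partner + product → 2 product (7.524 /M²/h)

At two percent turned, the north run goes at 45 mM/h against 15 mM/h in the south-west run, 3.07 times the rate on 3.00 times the coupling partner. Carried back from the gap at 160 h in the south-west run, τ puts the gap at 130 h at 3.45 mM, and the reading of 76.7 mM there leaves a gap of 3.30 mM.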